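**Retrosynthetic overview**

1. The last bond made is ring oxygen–C10 of the furan-3(2H)-one (ring O, C3, C2, C1, C10). The enabling feature is that C10 is a quaternary ether carbon α to the C1 ketone, with an anti C9 hydroxyl beside it and the ring oxygen on C3, 1,5 to C10. That is the signature of a 9,10-epoxide opened at C10 with inversion by the C3 enol oxygen of a C1/C3 β-diketone, which is released in the flask from a macrocyclic epoxy ynone.
2. The ten-membered carbocycle is closed at C1–C2 by a chromium/nickel-mediated iodoalkyne–aldehyde addition.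
3. C7–C8 and the methylidene lactone come from an indium Barbier union of a 3-(bromomethyl)butenolide with an α,β-epoxy aldehyde; the C8 isobutyrate is installed by Mitsunobu inversion.
4. The butenolide comes from (Z)-3-methylpent-2-en-4-yn-1-ol (asymmetric alkynylation sets C6, carbonylation closes the lactone). The epoxy aldehyde comes from silyloxyacetone (Wittig, then asymmetric epoxidation sets C9 and C10).
5. Ring order: lactone (step 5), oxirane as a temporary ring (step 9), ten-membered carbocycle (step 16), furanone with loss of the oxirane (step 18).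

Key step: step 18

Remark: atoms are numbered as in the germacrane skeleton of the target (ring C1–C10, C11–C13 in the methylidene lactone, C14 on C10, C15 on C4). CIP letters quoted for an intermediate refer to that intermediate.
Assumption: compounds 1, 5, 11 and 12 are taken as commercially available.

**Route**

Step 1
Reactants: 1 (Z)-3-methylpent-2-en-4-yn-1-ol
Product: 3 (Z)-3-methyl-5-(trimethylsilyl)pent-2-en-4-yn-1-ol, via bis-silyl ether 2 (not isolated)
Conditions: n-BuLi (2.2 equiv), THF, −78 °C; Me3SiCl (2.3 equiv), −78 °C to rt; then 1 M HCl, rt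
Reagents that add atoms: chlorotrimethylsilane, C[Si](C)(C)Cl
Why: Double deprotonation and C,O-bis-silylation, after which only the acid-labile O–Si bond is cleaved on work-up (C-silylation of a terminal alkyne), leaving the Z alkene untouched.

Step 2
Reactants: 3 (Z)-3-methyl-5-(trimethylsilyl)pent-2-en-4-yn-1-ol
Product: 4 (Z)-3-methyl-5-(trimethylsilyl)pent-2-en-4-ynal
Conditions: MnO2 (excess), CH2Cl2, rt, dark
Reagents that add atoms: none
Why: Allylic alcohol oxidation with MnO2 is mild enough that the (Z)-enal geometry should be kept.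

Step 3
Reactants: 4 (Z)-3-methyl-5-(trimethylsilyl)pent-2-en-4-ynal; 5 tert-butyldimethyl(prop-2-yn-1-yloxy)silane
Product: 6 (4R,5Z)-1-[(tert-butyldimethylsilyl)oxy]-6-methyl-8-(trimethylsilyl)oct-5-ene-2,7-diyn-4-ol
Conditions: Me2Zn (3 equiv), (S,S)-ProPhenol (20 mol%), Ph3PO (40 mol%), toluene, 0 °C (ligand enantiomer chosen for Si-face addition; the antipode is used if the sense proves opposite)
Reagents that add atoms: none
Why: Catalytic asymmetric 1,2-alkynylation of an enal by a zinc acetylide under a dinuclear zinc–ProPhenol catalyst, whose Si-face delivery sets C6 as R, while the silyl cap keeps the enyne terminus from acting as a second acetylide.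

Step 4
Reactants: 6 (4R,5Z)-1-[(tert-butyldimethylsilyl)oxy]-6-methyl-8-(trimethylsilyl)oct-5-ene-2,7-diyn-4-ol
Product: 8 (2Z,4R,5Z)-1-[(tert-butyldimethylsilyl)oxy]-2-iodo-6-methyl-8-(trimethylsilyl)octa-2,5-dien-7-yn-4-ol, via cyclic alkenylaluminate 7 (not isolated)
Conditions: NaAlH2(OCH2CH2OMe)2 (1.6 equiv), THF, 0 °C; then I2, −78 to 0 °C
Reagents that add atoms: iodine, II
Why: Hydroxyl-directed trans-hydroalumination of the propargylic alcohol puts aluminium on the distal alkyne carbon in a five-membered alkoxy aluminate, and iodinolysis with retention gives the (Z)-iodoalkene with iodine cis to the carbinol; the silylated enyne has no directing hydroxyl and should stay.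

Step 5
Reactants: 8 (2Z,4R,5Z)-1-[(tert-butyldimethylsilyl)oxy]-2-iodo-6-methyl-8-(trimethylsilyl)octa-2,5-dien-7-yn-4-ol
Product: 9 (5R)-3-{[(tert-butyldimethylsilyl)oxy]methyl}-5-[(Z)-2-methyl-4-(trimethylsilyl)but-1-en-3-yn-1-yl]furan-2(5H)-one
Conditions: PdCl2(PPh3)2 (5 mol%), CO (1 atm), K2CO3, THF, 35 °C
Reagents that add atoms: carbon monoxide, [C-]#[O+]
Why: Palladium-catalysed carbonylative lactonisation (oxidative addition of the vinyl iodide to zerovalent palladium formed in situ, CO insertion, capture of the acyl-palladium by the cis C6 hydroxyl) closes the butenolide without touching the C6 stereocenter.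

Step 6
Reactants: 9 (5R)-3-{[(tert-butyldimethylsilyl)oxy]methyl}-5-[(Z)-2-methyl-4-(trimethylsilyl)but-1-en-3-yn-1-yl]furan-2(5H)-one
Product: 10 (5R)-3-(bromomethyl)-5-[(Z)-2-methyl-4-(trimethylsilyl)but-1-en-3-yn-1-yl]furan-2(5H)-one
Conditions: Ph3PBr2 (1.3 equiv), CH2Cl2, 0 °C to rt
Reagents that add atoms: dibromotriphenylphosphorane, BrP(Br)(c1ccccc1)(c1ccccc1)c1ccccc1
Why: Dibromotriphenylphosphorane converts a primary allylic silyl ether directly into the bromide (alkoxyphosphonium bromide, then SN2) under neutral conditions that should not epimerise C6.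

Step 7
Reactants: 11 1-[(tert-butyldimethylsilyl)oxy]propan-2-one; 12 ethyl 2-(triphenylphosphoranylidene)acetate
Product: 13 ethyl (E)-4-[(tert-butyldimethylsilyl)oxy]-3-methylbut-2-enoate
Conditions: toluene, 100 °C
Reagents that add atoms: none
Why: Wittig olefination of an α-silyloxy ketone with a stabilised ylide, in which the E isomer (ester trans to CH2OSi) is expected to dominate and the minor Z isomer is removed by chromatography.

Step 8
Reactants: 13 ethyl (E)-4-[(tert-butyldimethylsilyl)oxy]-3-methylbut-2-enoate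
Product: 14 (E)-4-[(tert-butyldimethylsilyl)oxy]-3-methylbut-2-en-1-ol
Conditions: i-Bu2AlH (2.2 equiv), CH2Cl2, −78 °C
Reagents that add atoms: none
Why: 1,2-Reduction of the enoate to the allylic alcohol with i-Bu2AlH at low temperature leaves the silyl ether and the alkene geometry unaffected.

Step 9
Reactants: 14 (E)-4-[(tert-butyldimethylsilyl)oxy]-3-methylbut-2-en-1-ol
Product: 15 [(2R,3R)-3-{[(tert-butyldimethylsilyl)oxy]methyl}-3-methyloxiran-2-yl]methanol
Conditions: Ti(OiPr)4 (10 mol%), D-(−)-diethyl tartrate (12 mol%), t-BuOOH, 4 Å MS, CH2Cl2, −20 °C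
Reagents that add atoms: tert-butyl hydroperoxide, CC(C)(C)OO
Why: Sharpless asymmetric epoxidation of an (E)-3,3-disubstituted primary allylic alcohol, in which the D-tartrate ligand selects the face that gives the (2R,3R)-epoxide and so sets C9 and C10, the trans relation of C8 and C1 on the oxirane following from the E alkene.

Step 10
Reactants: 15 [(2R,3R)-3-{[(tert-butyldimethylsilyl)oxy]methyl}-3-methyloxiran-2-yl]methanol
Product: 16 (2S,3R)-3-{[(tert-butyldimethylsilyl)oxy]methyl}-3-methyloxirane-2-carbaldehyde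
Conditions: Dess–Martin periodinane, NaHCO3, CH2Cl2, 0 °C to rt
Reagents that add atoms: none
Why: Buffered Dess–Martin oxidation should give the α,β-epoxy aldehyde without epoxide opening or epimerisation at C9.

Step 11
Reactants: 10 (5R)-3-(bromomethyl)-5-[(Z)-2-methyl-4-(trimethylsilyl)but-1-en-3-yn-1-yl]furan-2(5H)-one; 16 (2S,3R)-3-{[(tert-butyldimethylsilyl)oxy]methyl}-3-methyloxirane-2-carbaldehyde
Product: 17 (4R,5R)-4-[(R)-hydroxy{(2R,3R)-3-[(tert-butyldimethylsilyloxy)methyl]-3-methyloxiran-2-yl}methyl]-3-methylidene-5-[(Z)-2-methyl-4-(trimethylsilyl)but-1-en-3-yn-1-yl]oxolan-2-one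
Conditions: In powder (1.5 equiv), THF–H2O 3:1, rt
Reagents that add atoms: none
Why: Indium-mediated Barbier allylation in which the allylindium from 10 reacts at its γ-carbon (C7) through a chair Zimmerman–Traxler transition state on the butenolide face anti to the C6 alkenyl group (sets C7, trans lactone), and the ring-locked allyl geometry gives anti simple selectivity that coincides with Felkin–Anh attack on the epoxy aldehyde, so C8 should form as the (8R) carbinol, the epimer needed for step 12.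

Step 12
Reactants: 17 (4R,5R)-4-[(R)-hydroxy{(2R,3R)-3-[(tert-butyldimethylsilyloxy)methyl]-3-methyloxiran-2-yl}methyl]-3-methylidene-5-[(Z)-2-methyl-4-(trimethylsilyl)but-1-en-3-yn-1-yl]oxolan-2-one
Product: 18 (4S,5R)-4-[(S)-{(2R,3R)-3-[(tert-butyldimethylsilyloxy)methyl]-3-methyloxiran-2-yl}(2-methylpropanoyloxy)methyl]-3-methylidene-5-[(Z)-2-methyl-4-(trimethylsilyl)but-1-en-3-yn-1-yl]oxolan-2-one
Conditions: i-PrCO2H (3 equiv), PPh3 (3 equiv), DIAD (3 equiv), toluene, 0 °C to rt
Reagents that add atoms: 2-methylpropanoic acid, CC(C)C(=O)O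
Why: Mitsunobu esterification, in which SN2 displacement of the C8 oxyphosphonium by isobutyrate inverts C8 to the configuration of the target and installs the ester in the same step.

Step 13
Reactants: 18 (4S,5R)-4-[(S)-{(2R,3R)-3-[(tert-butyldimethylsilyloxy)methyl]-3-methyloxiran-2-yl}(2-methylpropanoyloxy)methyl]-3-methylidene-5-[(Z)-2-methyl-4-(trimethylsilyl)but-1-en-3-yn-1-yl]oxolan-2-one
Product: 19 (4S,5R)-4-[(S)-{(2R,3R)-3-(hydroxymethyl)-3-methyloxiran-2-yl}(2-methylpropanoyloxy)methyl]-3-methylidene-5-[(Z)-2-methyl-4-(trimethylsilyl)but-1-en-3-yn-1-yl]oxolan-2-one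
Conditions: HF·pyridine, pyridine, THF, 0 °C to rt
Reagents that add atoms: none
Why: Buffered HF·pyridine removes the primary silyl ether, while the C-silyl alkyne, the epoxide and both esters are expected to survive.

Step 14
Reactants: 19 (4S,5R)-4-[(S)-{(2R,3R)-3-(hydroxymethyl)-3-methyloxiran-2-yl}(2-methylpropanoyloxy)methyl]-3-methylidene-5-[(Z)-2-methyl-4-(trimethylsilyl)but-1-en-3-yn-1-yl]oxolan-2-one
Product: 20 (4S,5R)-4-[(S)-{(2R,3R)-3-(hydroxymethyl)-3-methyloxiran-2-yl}(2-methylpropanoyloxy)methyl]-5-[(Z)-4-iodo-2-methylbut-1-en-3-yn-1-yl]-3-methylideneoxolan-2-one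
Conditions: NIS (1.2 equiv), AgNO3 (10 mol%), acetone, rt, dark
Reagents that add atoms: N-iodosuccinimide, O=C1CCC(=O)N1I
Why: Silver-catalysed iododesilylation of the alkynylsilane gives the 1-iodoalkyne needed for the chromium-mediated closure under neutral conditions.

Step 15
Reactants: 20 (4S,5R)-4-[(S)-{(2R,3R)-3-(hydroxymethyl)-3-methyloxiran-2-yl}(2-methylpropanoyloxy)methyl]-5-[(Z)-4-iodo-2-methylbut-1-en-3-yn-1-yl]-3-methylideneoxolan-2-one
Product: 21 (4S,5R)-4-[(S)-{(2R,3S)-3-formyl-3-methyloxiran-2-yl}(2-methylpropanoyloxy)methyl]-5-[(Z)-4-iodo-2-methylbut-1-en-3-yn-1-yl]-3-methylideneoxolan-2-one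
Conditions: Dess–Martin periodinane, NaHCO3, CH2Cl2, 0 °C
Reagents that add atoms: none
Why: Dess–Martin oxidation of the primary alcohol gives an α,β-epoxy aldehyde that cannot enolise because C10 is quaternary.

Step 16
Reactants: 21 (4S,5R)-4-[(S)-{(2R,3S)-3-formyl-3-methyloxiran-2-yl}(2-methylpropanoyloxy)methyl]-5-[(Z)-4-iodo-2-methylbut-1-en-3-yn-1-yl]-3-methylideneoxolan-2-one
Product: 22 (1RS,6R,7S,8S,9R,10R)-9,10-epoxy-1-hydroxy-8-(2-methylpropanoyloxy)germacra-4Z,11(13)-dien-2-yn-12,6-olide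
Conditions: CrCl2 (8 equiv), NiCl2 (10 mol%), degassed THF, 2 mM, slow addition, rt
Reagents that add atoms: none
Why: Intramolecular Nozaki–Hiyama–Kishi reaction (nickel-catalysed C–I insertion, transmetalation to trivalent chromium, alkynyl addition to the aldehyde) closes the ten-membered ring at C1–C2 under high dilution, helped by the Z alkene and the trans lactone, and the C1 configuration does not matter because C1 is oxidised next.

Step 17
Reactants: 22 (1RS,6R,7S,8S,9R,10R)-9,10-epoxy-1-hydroxy-8-(2-methylpropanoyloxy)germacra-4Z,11(13)-dien-2-yn-12,6-olide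
Product: 23 (6R,7S,8S,9R,10S)-9,10-epoxy-8-(2-methylpropanoyloxy)-1-oxogermacra-4Z,11(13)-dien-2-yn-12,6-olide
Conditions: Dess–Martin periodinane, NaHCO3, CH2Cl2, 0 °C
Reagents that add atoms: none
Why: Dess–Martin oxidation of the propargylic alcohol gives the ynone and converges both C1 epimers.

Step 18
Reactants: 23 (6R,7S,8S,9R,10S)-9,10-epoxy-8-(2-methylpropanoyloxy)-1-oxogermacra-4Z,11(13)-dien-2-yn-12,6-olide
Product: 26 (6R,7S,8S,9R,10R)-9-hydroxy-8-(2-methylpropanoyloxy)-1-oxo-3,10-epoxygermacra-2,4Z,11(13)-trien-12,6-olide, via enaminone 24 (not isolated), via β-diketone 25 (not isolated)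
Conditions: Et2NH (1.05 equiv), THF, −20 °C; then 0.5 M aq. citric acid, 0 °C to rt; then NaHCO3 (aq) to pH 8–8.5, rt
Reagents that add atoms: water, O
Why: Proposed new method: diethylamine adds to C3 of the ynone to give enaminone 24, mild acid hydrolysis unmasks the C1/C3 β-diketone 25, and at pH 8–8.5 the diketonate oxygen on C3 attacks C10 of the α,β-epoxy ketone in an SN2 fashion (C10 is activated by the adjacent C1 carbonyl and by ring strain) while the departing C9 alkoxide is protonated by the aqueous medium. The closest known reaction types are the amine-mediated hydration of ynones to β-diketones, the opening of α,β-epoxy ketones by heteronucleophiles at the α-carbon, the 5-exo O-alkylation of β-dicarbonyl enols by tethered epoxides and the base-induced closure of γ-halo β-diketones to furan-3(2H)-ones. The furanone ring (O, C3, C2, C1, C10) closes transannularly in the 5-exo-tet mode, which bridges C3 and C10 of the ten-membered ring into the 11-oxabicyclo[6.2.1] core. C10 is set by inversion through backside attack on the (9R,10S)-oxirane made in step 9, and C9 keeps the oxirane oxygen as its free hydroxyl with retention, so the anti C9–OH/C10–O pattern of 26 follows from the trans-epoxide. The step needs O-alkylation at C10 and not 6-endo attack at C9: the planar O–C3–C2–C1 enolate holds the oxygen 1,5 to C10 and in line with the C10–O bond, C-alkylation would give a cyclopropane, and C9 is shielded by the C8 ester. One equivalent of amine at −20 °C should spare the methylidene lactone, and the weakly basic, non-Lewis-acidic end phase should avoid participation or migration of the C8 isobutyrate and retro-aldol cleavage of C9–C10.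

**Compound list**

1 | (Z)-3-methylpent-2-en-4-yn-1-ol | OC/C=C(/C)C#C | starting material
2 | trimethyl{[(2Z)-3-methyl-5-(trimethylsilyl)pent-2-en-4-yn-1-yl]oxy}silane | C[Si](C)(C)OC/C=C(/C)C#C[Si](C)(C)C | intermediate
3 | (Z)-3-methyl-5-(trimethylsilyl)pent-2-en-4-yn-1-ol | OC/C=C(/C)C#C[Si](C)(C)C | intermediate
4 | (Z)-3-methyl-5-(trimethylsilyl)pent-2-en-4-ynal | O=C/C=C(/C)C#C[Si](C)(C)C | intermediate
5 | tert-butyldimethyl(prop-2-yn-1-yloxy)silane | C#CCO[Si](C)(C)C(C)(C)C | starting material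
6 | (4R,5Z)-1-[(tert-butyldimethylsilyl)oxy]-6-methyl-8-(trimethylsilyl)oct-5-ene-2,7-diyn-4-ol | O[C@@H](C#CCO[Si](C)(C)C(C)(C)C)/C=C(/C)C#C[Si](C)(C)C | intermediate
7 | sodium cyclic alkenylaluminate from 6 (five-membered ring of alkoxide O, Al, the carbon bearing CH2OSi, the adjacent CH and the carbinol carbon; two 2-methoxyethoxy groups on Al) | [Na+].COCCO[Al-]1(OCCOC)O[C@H](/C=C(/C)C#C[Si](C)(C)C)C=C1CO[Si](C)(C)C(C)(C)C | intermediate
8 | (2Z,4R,5Z)-1-[(tert-butyldimethylsilyl)oxy]-2-iodo-6-methyl-8-(trimethylsilyl)octa-2,5-dien-7-yn-4-ol | O[C@@H](/C=C(\I)CO[Si](C)(C)C(C)(C)C)/C=C(/C)C#C[Si](C)(C)C | intermediate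
9 | (5R)-3-{[(tert-butyldimethylsilyl)oxy]methyl}-5-[(Z)-2-methyl-4-(trimethylsilyl)but-1-en-3-yn-1-yl]furan-2(5H)-one | O=C1O[C@H](/C=C(/C)C#C[Si](C)(C)C)C=C1CO[Si](C)(C)C(C)(C)C | intermediate
10 | (5R)-3-(bromomethyl)-5-[(Z)-2-methyl-4-(trimethylsilyl)but-1-en-3-yn-1-yl]furan-2(5H)-one | O=C1O[C@H](/C=C(/C)C#C[Si](C)(C)C)C=C1CBr | intermediate
11 | 1-[(tert-butyldimethylsilyl)oxy]propan-2-one | CC(=O)CO[Si](C)(C)C(C)(C)C | starting material
12 | ethyl 2-(triphenylphosphoranylidene)acetate | CCOC(=O)C=P(c1ccccc1)(c1ccccc1)c1ccccc1 | starting material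
13 | ethyl (E)-4-[(tert-butyldimethylsilyl)oxy]-3-methylbut-2-enoate | CCOC(=O)/C=C(\C)CO[Si](C)(C)C(C)(C)C | intermediate
14 | (E)-4-[(tert-butyldimethylsilyl)oxy]-3-methylbut-2-en-1-ol | OC/C=C(\C)CO[Si](C)(C)C(C)(C)C | intermediate
15 | [(2R,3R)-3-{[(tert-butyldimethylsilyl)oxy]methyl}-3-methyloxiran-2-yl]methanol | CC(C)(C)[Si](C)(C)OC[C@@]1(C)O[C@@H]1CO | intermediate
16 | (2S,3R)-3-{[(tert-butyldimethylsilyl)oxy]methyl}-3-methyloxirane-2-carbaldehyde | CC(C)(C)[Si](C)(C)OC[C@@]1(C)O[C@@H]1C=O | intermediate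
17 | (4R,5R)-4-[(R)-hydroxy{(2R,3R)-3-[(tert-butyldimethylsilyloxy)methyl]-3-methyloxiran-2-yl}methyl]-3-methylidene-5-[(Z)-2-methyl-4-(trimethylsilyl)but-1-en-3-yn-1-yl]oxolan-2-one | C=C1C(=O)O[C@H](/C=C(/C)C#C[Si](C)(C)C)[C@H]1[C@@H](O)[C@H]2O[C@]2(C)CO[Si](C)(C)C(C)(C)C | intermediate
18 | (4S,5R)-4-[(S)-{(2R,3R)-3-[(tert-butyldimethylsilyloxy)methyl]-3-methyloxiran-2-yl}(2-methylpropanoyloxy)methyl]-3-methylidene-5-[(Z)-2-methyl-4-(trimethylsilyl)but-1-en-3-yn-1-yl]oxolan-2-one | C=C1C(=O)O[C@H](/C=C(/C)C#C[Si](C)(C)C)[C@H]1[C@H](OC(=O)C(C)C)[C@H]2O[C@]2(C)CO[Si](C)(C)C(C)(C)C | intermediate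
19 | (4S,5R)-4-[(S)-{(2R,3R)-3-(hydroxymethyl)-3-methyloxiran-2-yl}(2-methylpropanoyloxy)methyl]-3-methylidene-5-[(Z)-2-methyl-4-(trimethylsilyl)but-1-en-3-yn-1-yl]oxolan-2-one | C=C1C(=O)O[C@H](/C=C(/C)C#C[Si](C)(C)C)[C@H]1[C@H](OC(=O)C(C)C)[C@H]2O[C@]2(C)CO | intermediate
20 | (4S,5R)-4-[(S)-{(2R,3R)-3-(hydroxymethyl)-3-methyloxiran-2-yl}(2-methylpropanoyloxy)methyl]-5-[(Z)-4-iodo-2-methylbut-1-en-3-yn-1-yl]-3-methylideneoxolan-2-one | C=C1C(=O)O[C@H](/C=C(/C)C#CI)[C@H]1[C@H](OC(=O)C(C)C)[C@H]2O[C@]2(C)CO | intermediate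
21 | (4S,5R)-4-[(S)-{(2R,3S)-3-formyl-3-methyloxiran-2-yl}(2-methylpropanoyloxy)methyl]-5-[(Z)-4-iodo-2-methylbut-1-en-3-yn-1-yl]-3-methylideneoxolan-2-one | C=C1C(=O)O[C@H](/C=C(/C)C#CI)[C@H]1[C@H](OC(=O)C(C)C)[C@H]2O[C@]2(C)C=O | intermediate
22 | (1RS,6R,7S,8S,9R,10R)-9,10-epoxy-1-hydroxy-8-(2-methylpropanoyloxy)germacra-4Z,11(13)-dien-2-yn-12,6-olide | C=C1C(=O)O[C@@H]2/C=C(/C)C#CC(O)[C@@]3(C)O[C@@H]3[C@@H](OC(=O)C(C)C)[C@@H]12 | intermediate
23 | (6R,7S,8S,9R,10S)-9,10-epoxy-8-(2-methylpropanoyloxy)-1-oxogermacra-4Z,11(13)-dien-2-yn-12,6-olide | C=C1C(=O)O[C@@H]2/C=C(/C)C#CC(=O)[C@@]3(C)O[C@@H]3[C@@H](OC(=O)C(C)C)[C@@H]12 | intermediate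
24 | (6R,7S,8S,9R,10S)-3-(diethylamino)-9,10-epoxy-8-(2-methylpropanoyloxy)-1-oxogermacra-2,4Z,11(13)-trien-12,6-olide | C=C1C(=O)O[C@@H]2/C=C(/C)C(N(CC)CC)=CC(=O)[C@@]3(C)O[C@@H]3[C@@H](OC(=O)C(C)C)[C@@H]12 | intermediate
25 | (6R,7S,8S,9R,10S)-9,10-epoxy-8-(2-methylpropanoyloxy)-1,3-dioxogermacra-4Z,11(13)-dien-12,6-olide | C=C1C(=O)O[C@@H]2/C=C(/C)C(=O)CC(=O)[C@@]3(C)O[C@@H]3[C@@H](OC(=O)C(C)C)[C@@H]12 | intermediate
26 | (6R,7S,8S,9R,10R)-9-hydroxy-8-(2-methylpropanoyloxy)-1-oxo-3,10-epoxygermacra-2,4Z,11(13)-trien-12,6-olide | C=C1C(=O)O[C@@H]2/C=C(/C)C3=CC(=O)[C@](C)(O3)[C@H](O)[C@@H](OC(=O)C(C)C)[C@@H]12 | target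

**Step count and risks**

Total step count: 18. Longest linear sequence: 14 steps (steps 1–6 and 11–18, from compound 1).

Steps most likely to fail:

1. Step 18. The enol oxygen may attack C9 in the 6-endo sense and give a dihydropyranone, the C8 ester may take part in epoxide opening during the acidic phase, or the amine may add to the methylidene lactone. The fallback uses known chemistry and closes the other C–O bond of the furanone. It sets out from 22 and comes back at 26. Acid-catalysed hydrolysis of the trisubstituted epoxide at the tertiary carbon C10 with inversion (dilute HClO4, THF–H2O, 0 °C) gives the 1,9,10-triol F1, which already carries the C9 and C10 configurations of the target. MnO2 in CH2Cl2 oxidises only the propargylic C1 hydroxyl and gives the 9,10-dihydroxy ynone F2. Ph3PAuNTf2 (monovalent gold, 5 mol%) in CH2Cl2 at rt then closes the furanone by 5-endo-dig addition of the tertiary C10 hydroxyl to C3 of the ynone, the established closure for γ-hydroxy ynones, and gives 26.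

2. Step 16. Oligomerisation may outrun ring closure, or the strained ten-membered transition state may not be reached before the alkynylchromium is quenched. The fallback makes the same C1–C2 bond by palladium/copper acyl alkynylation and delivers the ynone directly. It sets out from 19 and comes back at 23. Bu4NF buffered with AcOH in THF at 0 °C removes the alkynyl silyl group and gives the terminal alkyne alcohol F3. TEMPO (cat.) and PhI(OAc)2 in MeCN–H2O oxidise the primary alcohol to the epoxy carboxylic acid F4. 1-Chloro-N,N,2-trimethylprop-1-en-1-amine in CH2Cl2 gives the acid chloride F5 under neutral conditions. Slow addition of F5 to PdCl2(PPh3)2 (5 mol%), CuI (10 mol%) and Et3N in THF at high dilution then closes the ring by intramolecular acyl Sonogashira coupling to give 23.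

3. Step 12. The hindered C8 oxyphosphonium may eliminate or fail to be displaced by the weakly acidic isobutyric acid, leaving 17 unchanged. The fallback separates activation and displacement. It sets out from 17 and comes back at 18. ClCH2SO2Cl and pyridine in CH2Cl2 at 0 °C give the C8 chloromethanesulfonate F6 with retention. CsO2CCHMe2 with 18-crown-6 in toluene at 50 °C then displaces it with inversion to give 18.

**Further compounds**

F1 | step 18 | 1,9,10-trihydroxy-8-(2-methylpropanoyloxy)germacra-4Z,11(13)-dien-2-yn-12,6-olide, C6–C10 configured as in 26, C1 epimers | C=C1C(=O)O[C@@H]2/C=C(/C)C#CC(O)[C@](C)(O)[C@H](O)[C@@H](OC(=O)C(C)C)[C@@H]12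
F2 | step 18 | 9,10-dihydroxy-8-(2-methylpropanoyloxy)-1-oxogermacra-4Z,11(13)-dien-2-yn-12,6-olide, C6–C10 configured as in 26 | C=C1C(=O)O[C@@H]2/C=C(/C)C#CC(=O)[C@](C)(O)[C@H](O)[C@@H](OC(=O)C(C)C)[C@@H]12
F3 | step 16 | desilylated terminal alkyne analogue of 19 (primary alcohol) | C=C1C(=O)O[C@H](/C=C(/C)C#C)[C@H]1[C@H](OC(=O)C(C)C)[C@H]2O[C@]2(C)CO
F4 | step 16 | epoxy carboxylic acid from F3 (C1 as CO2H) | C=C1C(=O)O[C@H](/C=C(/C)C#C)[C@H]1[C@H](OC(=O)C(C)C)[C@H]2O[C@]2(C)C(=O)O
F5 | step 16 | acid chloride of F4 | C=C1C(=O)O[C@H](/C=C(/C)C#C)[C@H]1[C@H](OC(=O)C(C)C)[C@H]2O[C@]2(C)C(=O)Cl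
F6 | step 12 | C8 chloromethanesulfonate of 17 | C=C1C(=O)O[C@H](/C=C(/C)C#C[Si](C)(C)C)[C@H]1[C@@H](OS(=O)(=O)CCl)[C@H]2O[C@]2(C)CO[Si](C)(C)C(C)(C)C
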